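## Retrosynthetic overview

1. Feature used: the CH2 bridge joins pyrone C3 to arene C1', and the neighbouring arene carbon C2' carries a free OH. The six atoms O(phenol)–C2'–C1'–CH2–C3–C2(=O) therefore map onto a chroman-2-one ring, in which pyrone C2, C3 and C4 are held as a malonyl unit (lactone carbonyl, ring α-carbon, exocyclic carboxyl).
2. Key disconnections: pyrone C4–C5 (C-acylation of the silyl enol ether of pentan-3-one by the chromanone-3-carbonyl chloride) and pyrone O1–C2 (the ketone enol oxygen displaces the phenol oxygen at the lactone carbonyl).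
3. The 2-oxochromane-3-carboxylic acid goes back to a formylated acylphloroglucinol monomethyl ether and Meldrum's acid (reductive Knoevenagel, then lactonisation by the ortho phenol). The arene goes back to phloroglucinol and (R)-2-methylbutanoic acid, which supplies the only stereocentre.
4. Ring order: arene (bought, then acylated, methylated, formylated), chroman-2-one (temporary ring), 4-hydroxy-2-pyrone (closed last, as the chromanone opens).

Key step: step 9

Assumption: (R)-2-methylbutanoic acid is bought enantiopure. The C3 epimers of chromanones 11 and 14–16, the tautomers of 16 and the E/Z isomers of 13 are carried as mixtures, because all these centres end as sp2 carbons of the pyrone.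

## Route

Step 1
Reactants: 1 (R)-2-methylbutanoic acid
Product: 2 (R)-2-methylbutanoyl chloride
Conditions: (COCl)2 (1.1 equiv), DMF (cat.), CH2Cl2, 0 → 23 °C; used as a solution
Reagents that add atoms: oxalyl chloride, ClC(=O)C(=O)Cl
Why: Acid chloride formation through the catalytic Vilsmeier-type chloroiminium species runs without any base, so no ketene can form and the α-stereocentre should be kept.

Step 2
Reactants: 3 phloroglucinol (anhydrous); 2 (R)-2-methylbutanoyl chloride
Product: 4 (2R)-2-methyl-1-(2,4,6-trihydroxyphenyl)butan-1-one
Conditions: AlCl3 (3.5 equiv), PhNO2/CH2Cl2, 0 → 23 °C; then ice, 1 M HCl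
Reagents that add atoms: none
Why: Friedel–Crafts C-acylation of the very electron-rich phloroglucinol should stop at the mono-ketone because the product is deactivated as its aluminium chelate, and the base-free medium at or below room temperature should leave the α-stereocentre intact.

Step 3
Reactants: 4 (2R)-2-methyl-1-(2,4,6-trihydroxyphenyl)butan-1-one
Product: 5 (2R)-1-(2,6-dihydroxy-4-methoxyphenyl)-2-methylbutan-1-one
Conditions: Me2SO4 (1.0 equiv), K2CO3 (1.0 equiv), acetone, 0 → 23 °C
Reagents that add atoms: dimethyl sulfate, COS(=O)(=O)OC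
Why: Williamson-type O-methylation should be selective because the 4-OH para to the ketone is the most acidic hydroxyl and the only one not hydrogen-bonded to the carbonyl, so one equivalent of carbonate and of dimethyl sulfate alkylates it first, while the phenoxide-conjugated ketone is too poor an acceptor to enolise at the stereocentre.

Step 4
Reactants: 5 (2R)-1-(2,6-dihydroxy-4-methoxyphenyl)-2-methylbutan-1-one
Product: 7 2,4-dihydroxy-6-methoxy-3-[(2R)-2-methylbutanoyl]benzaldehyde, via aryl iminium chloride 6 (not isolated)
Conditions: POCl3 (1.3 equiv), DMF (3 equiv), EtOAc, 0 → 23 °C; then H2O, 23 → 50 °C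
Reagents that add atoms: N,N-dimethylformamide, CN(C)C=O; water, O
Why: Vilsmeier–Haack formylation attacks one of the two equivalent free ring positions of the electron-rich arene and stops after one formyl group because the iminium product 6 is deactivated; aqueous hydrolysis of 6 then releases the aldehyde whose carbon becomes the bridge CH2.

Step 5
Reactants: 7 2,4-dihydroxy-6-methoxy-3-[(2R)-2-methylbutanoyl]benzaldehyde; 8 Meldrum's acid (2,2-dimethyl-1,3-dioxane-4,6-dione)
Product: 10 5-{[2,4-dihydroxy-6-methoxy-3-((2R)-2-methylbutanoyl)phenyl]methyl}-2,2-dimethyl-1,3-dioxane-4,6-dione, via arylidene Meldrum's acid 9 (not isolated)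
Conditions: Hantzsch ester (diethyl 2,6-dimethyl-1,4-dihydropyridine-3,5-dicarboxylate, 1.1 equiv), L-proline (20 mol %), EtOH, 23 °C
Reagents that add atoms: none
Why: Proline-catalysed Knoevenagel condensation gives the highly electrophilic arylidene 9, which is reduced in the same flask by hydride transfer from the Hantzsch ester (three-component reductive alkylation) without touching the chelated aryl ketone.

Step 6
Reactants: 10 5-{[2,4-dihydroxy-6-methoxy-3-((2R)-2-methylbutanoyl)phenyl]methyl}-2,2-dimethyl-1,3-dioxane-4,6-dione
Product: 11 7-hydroxy-5-methoxy-8-[(2R)-2-methylbutanoyl]-2-oxochromane-3-carboxylic acid (C3 epimers)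
Conditions: PhMe, 85 °C, acetone allowed to distil off
Reagents that add atoms: none
Why: Intramolecular transesterification (phenolysis of the Meldrum's acid ring) by the only hydroxyl ortho to the benzylic carbon, with loss of acetone, closes the six-membered aryl lactone and frees the carboxylic acid below the temperature at which the malonic half-acid decarboxylates; the new C3 centre forms as an epimer mixture of no consequence.

Step 7
Reactants: 12 pentan-3-one
Product: 13 3-(trimethylsilyloxy)pent-2-ene (E/Z mixture)
Conditions: TMSOTf (1.1 equiv), Et3N (1.3 equiv), CH2Cl2, 0 °C; pentane extraction, distillation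
Reagents that add atoms: trimethylsilyl trifluoromethanesulfonate, C[Si](C)(C)OS(=O)(=O)C(F)(F)F
Why: Soft enolisation of the symmetric ketone with a silyl triflate and triethylamine gives a single constitutional silyl enol ether, whose double-bond geometry does not matter because this carbon ends as sp2 C5 of the pyrone.

Step 8
Reactants: 11 7-hydroxy-5-methoxy-8-[(2R)-2-methylbutanoyl]-2-oxochromane-3-carboxylic acid
Product: 15 5-methoxy-8-[(2R)-2-methylbutanoyl]-2-oxo-7-(trimethylsilyloxy)chromane-3-carbonyl chloride (C3 epimers), via bis(trimethylsilyl) derivative 14 (not isolated)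
Conditions: MSTFA (2.5 equiv), CH2Cl2, 40 °C, then volatiles removed at 0.1 mbar; (COCl)2 (1.1 equiv), DMF (cat.), CH2Cl2, 0 → 23 °C; volatiles removed, used at once
Reagents that add atoms: N-methyl-N-(trimethylsilyl)trifluoroacetamide, CN(C(=O)C(F)(F)F)[Si](C)(C)C; oxalyl chloride, ClC(=O)C(=O)Cl
Why: Persilylation with a neutral silyl amide, followed by silyl ester to acid chloride exchange with oxalyl chloride and catalytic DMF, gives the acid chloride with release of chlorotrimethylsilane, CO and CO2 instead of HCl, so the aryl lactone and the chelation-shielded aryl silyl ether should survive.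

Step 9
Reactants: 15 5-methoxy-8-[(2R)-2-methylbutanoyl]-2-oxo-7-(trimethylsilyloxy)chromane-3-carbonyl chloride; 13 3-(trimethylsilyloxy)pent-2-ene
Product: 18 6-ethyl-4-hydroxy-3-{[2,4-dihydroxy-6-methoxy-3-((2R)-2-methylbutanoyl)phenyl]methyl}-5-methyl-2H-pyran-2-one (CNP0199908.1), via triketone 16 (not isolated), via O-silyl pyrone 17 (not isolated)
Conditions: 13 (2.5 equiv), ZnCl2 (20 mol %), CH2Cl2/Et2O, 0 → 23 °C; then PhMe, 60 °C; then 1 M HCl, THF, 23 °C
Reagents that add atoms: none
Why: Proposed new method: ZnCl2 activates acid chloride 15 so that the nucleophilic C2 of enol ether 13 attacks the chlorocarbonyl carbon (pyrone C4–C5 bond, chlorotrimethylsilane lost) to give the 3-(2-methyl-3-oxopentanoyl)chroman-2-one 16, which is a 3,5-dioxo acid held as its aryl ester; the enol oxygen of its terminal ethyl ketone then adds to the lactone carbonyl and the tetrahedral intermediate collapses with expulsion of the tethered phenoxide (pyrone O1–C2 bond), so the 2-pyrone closes as the chroman-2-one opens, and tautomerisation to the acidic 4-hydroxy-2-pyrone 17 makes the ring switch irreversible. The closest known reaction types are the ZnCl2-catalysed C-acylation of ketone silyl enol ethers by acid chlorides, the one-step synthesis of 4-hydroxy-2-pyrones from silyl enol ethers and malonyl dichlorides, and the lactonisation of 3,5-dioxo esters to 4-hydroxy-2-pyrones; new here is that the ester leaving group is the ring oxygen of an aryl lactone, so that closing one ring opens the other. The pyrone ring closes by a 6-exo-trig addition–elimination of an enol oxygen at an activated aryl ester carbonyl. No stereocentre is created, since C3 of the chromanone and the methyl-bearing carbon of 16 both end as sp2 pyrone carbons, and the (R) centre beside the hindered aryl ketone is not exposed to base. The step needs C- rather than O-acylation of 13, which Lewis acid catalysis (as opposed to fluoride or enolate conditions) should secure, and closure on the lactone carbonyl only, which holds because it is the single electrophilic carbonyl the distal enol oxygen can reach through a six-membered transition state. Because the CH2 bridge is already bonded to both the arene and the malonyl carbon, symmetrical methylene-bis products cannot arise, and the final acid work-up removes the aryl silyl ether.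

## Compound list

1 | (R)-2-methylbutanoic acid | OC(=O)[C@H](C)CC | starting material
2 | (R)-2-methylbutanoyl chloride | ClC(=O)[C@H](C)CC | intermediate
3 | phloroglucinol (benzene-1,3,5-triol) | Oc1cc(O)cc(O)c1 | starting material
4 | (2R)-2-methyl-1-(2,4,6-trihydroxyphenyl)butan-1-one | Oc1cc(O)c(C(=O)[C@H](C)CC)c(O)c1 | intermediate
5 | (2R)-1-(2,6-dihydroxy-4-methoxyphenyl)-2-methylbutan-1-one | COc1cc(O)c(C(=O)[C@H](C)CC)c(O)c1 | intermediate
6 | N-{[2,4-dihydroxy-6-methoxy-3-((2R)-2-methylbutanoyl)phenyl]methylidene}-N-methylmethanaminium chloride (aryl iminium chloride, not isolated) | COc1cc(O)c(C(=O)[C@H](C)CC)c(O)c1C=[N+](C)C.[Cl-] | intermediate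
7 | 2,4-dihydroxy-6-methoxy-3-[(2R)-2-methylbutanoyl]benzaldehyde | COc1cc(O)c(C(=O)[C@H](C)CC)c(O)c1C=O | intermediate
8 | Meldrum's acid (2,2-dimethyl-1,3-dioxane-4,6-dione) | CC1(C)OC(=O)CC(=O)O1 | starting material
9 | 5-{[2,4-dihydroxy-6-methoxy-3-((2R)-2-methylbutanoyl)phenyl]methylidene}-2,2-dimethyl-1,3-dioxane-4,6-dione (arylidene Meldrum's acid, not isolated) | COc1cc(O)c(C(=O)[C@H](C)CC)c(O)c1C=C1C(=O)OC(C)(C)OC1=O | intermediate
10 | 5-{[2,4-dihydroxy-6-methoxy-3-((2R)-2-methylbutanoyl)phenyl]methyl}-2,2-dimethyl-1,3-dioxane-4,6-dione | COc1cc(O)c(C(=O)[C@H](C)CC)c(O)c1CC1C(=O)OC(C)(C)OC1=O | intermediate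
11 | 7-hydroxy-5-methoxy-8-[(2R)-2-methylbutanoyl]-2-oxochromane-3-carboxylic acid (C3 epimers) | COc1cc(O)c(C(=O)[C@H](C)CC)c2OC(=O)C(C(=O)O)Cc12 | intermediate
12 | pentan-3-one | CCC(=O)CC | starting material
13 | 3-(trimethylsilyloxy)pent-2-ene (E/Z mixture) | CC=C(CC)O[Si](C)(C)C | intermediate
14 | trimethylsilyl 5-methoxy-8-[(2R)-2-methylbutanoyl]-2-oxo-7-(trimethylsilyloxy)chromane-3-carboxylate (C3 epimers, not isolated) | COc1cc(O[Si](C)(C)C)c(C(=O)[C@H](C)CC)c2OC(=O)C(C(=O)O[Si](C)(C)C)Cc12 | intermediate
15 | 5-methoxy-8-[(2R)-2-methylbutanoyl]-2-oxo-7-(trimethylsilyloxy)chromane-3-carbonyl chloride (C3 epimers) | COc1cc(O[Si](C)(C)C)c(C(=O)[C@H](C)CC)c2OC(=O)C(C(=O)Cl)Cc12 | intermediate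
16 | 5-methoxy-8-[(2R)-2-methylbutanoyl]-3-(2-methyl-3-oxopentanoyl)-7-(trimethylsilyloxy)chroman-2-one (triketone, epimers and tautomers, not isolated) | COc1cc(O[Si](C)(C)C)c(C(=O)[C@H](C)CC)c2OC(=O)C(C(=O)C(C)C(=O)CC)Cc12 | intermediate
17 | 6-ethyl-4-hydroxy-3-{[2-hydroxy-6-methoxy-3-((2R)-2-methylbutanoyl)-4-(trimethylsilyloxy)phenyl]methyl}-5-methyl-2H-pyran-2-one (O-silyl pyrone, not isolated) | CCc1oc(=O)c(Cc2c(OC)cc(O[Si](C)(C)C)c(C(=O)[C@H](C)CC)c2O)c(O)c1C | intermediate
18 | 6-ethyl-4-hydroxy-3-{[2,4-dihydroxy-6-methoxy-3-((2R)-2-methylbutanoyl)phenyl]methyl}-5-methyl-2H-pyran-2-one (CNP0199908.1) | CCc1oc(=O)c(Cc2c(OC)cc(O)c(C(=O)[C@H](C)CC)c2O)c(O)c1C | target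

## Step count and risks

Total steps: 9. Longest linear sequence: 8 steps (steps 1–6, 8 and 9, from acid 1 to target 18); step 7 is a one-step side branch.

Steps most likely to fail:

1. Step 9 (proposed new method). The enol ether may be acylated on oxygen instead of carbon, the acid chloride may lose HCl and self-condense before it meets the enol ether, or the sequence may stop at the open triketone if the enol oxygen does not displace the lactone oxygen. The fallback uses known chemistry and joins the two rings in the conventional way. Enol ether 13 and malonyl dichloride (Et2O, −78 → 23 °C) give 6-ethyl-4-hydroxy-5-methyl-2H-pyran-2-one F1 by the established silyl enol ether/malonyl dichloride pyrone synthesis. A proline-catalysed three-component reductive alkylation of F1 with aldehyde 7 and Hantzsch ester (CH2Cl2 or EtOH, 23 °C) then passes through 3-arylidene-6-ethyl-5-methylpyran-2,4-dione F2, which is reduced in the flask to the CH2-bridged product. This fallback sets out from 7 (with 13) and comes back to the route at 18; steps 5, 6 and 8 are then not needed.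

2. Step 5. Hydride transfer may be outrun by attack of the ortho phenol on the arylidene Meldrum's acid (premature lactonisation to a coumarin), or condensation of the hindered, electron-rich aldehyde may stall. The fallback accepts the cyclisation. Knoevenagel condensation of 7 with 8 (piperidinium acetate cat., EtOH, 60 °C) proceeds by way of 9 with loss of acetone and water to 7-hydroxy-5-methoxy-8-[(2R)-2-methylbutanoyl]-2-oxo-2H-chromene-3-carboxylic acid F3. Hydrogenation of its C3–C4 double bond (H2, Pd/C, EtOAc, 23 °C) gives the chromanone acid. This fallback sets out from 7 and comes back at 11, replacing steps 5 and 6.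

3. Step 2. The configuration next to the acyl carbon may erode through Lewis-acid-promoted enolisation of the acylium or ketone complex, and over-acylation may compete. The fallback forms the aryl ketone by organolithium addition, so the ketone is never exposed to AlCl3. Acid chloride 2 and N,O-dimethylhydroxylamine hydrochloride under two-phase Schotten–Baumann conditions (aq. K2CO3/CH2Cl2, 0 °C) give (2R)-N-methoxy-N,2-dimethylbutanamide F4. Commercial 5-methoxyresorcinol is converted (MOMCl, i-Pr2NEt, CH2Cl2) to 1-methoxy-3,5-bis(methoxymethoxy)benzene F5. Directed lithiation between the two MOM ethers (n-BuLi, THF, 0 °C) gives [4-methoxy-2,6-bis(methoxymethoxy)phenyl]lithium F6. F6 adds to F4 (−78 → 0 °C, then aq. NH4Cl) to give (2R)-1-[4-methoxy-2,6-bis(methoxymethoxy)phenyl]-2-methylbutan-1-one F7, the ketone being released only on work-up from the chelated adduct. Removal of both MOM groups (HCl, MeOH, 23 °C) gives the 4-O-methyl ketone. This fallback sets out from 2 and comes back at 5, and it also replaces the selective methylation of step 3.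

## Further compounds

F1 | step 9 | 6-ethyl-4-hydroxy-5-methyl-2H-pyran-2-one | CCc1oc(=O)cc(O)c1C
F2 | step 9 | 3-{[2,4-dihydroxy-6-methoxy-3-((2R)-2-methylbutanoyl)phenyl]methylidene}-6-ethyl-5-methyl-2H-pyran-2,4(3H)-dione | CCC1=C(C)C(=O)C(=Cc2c(OC)cc(O)c(C(=O)[C@H](C)CC)c2O)C(=O)O1
F3 | step 5 | 7-hydroxy-5-methoxy-8-[(2R)-2-methylbutanoyl]-2-oxo-2H-chromene-3-carboxylic acid | COc1cc(O)c(C(=O)[C@H](C)CC)c2OC(=O)C(C(=O)O)=Cc12
F4 | step 2 | (2R)-N-methoxy-N,2-dimethylbutanamide | CON(C)C(=O)[C@H](C)CC
F5 | step 2 | 1-methoxy-3,5-bis(methoxymethoxy)benzene | COCOc1cc(OC)cc(OCOC)c1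
F6 | step 2 | [4-methoxy-2,6-bis(methoxymethoxy)phenyl]lithium | [Li]c1c(OCOC)cc(OC)cc1OCOC
F7 | step 2 | (2R)-1-[4-methoxy-2,6-bis(methoxymethoxy)phenyl]-2-methylbutan-1-one | COCOc1cc(OC)cc(OCOC)c1C(=O)[C@H](C)CC
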